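Which flask holds the most trapped intermediate at 25 min, and how much does each hold?

| flask | substrate | partner | capture agent | remark | time |
|---|---|---|---|---|---|
| cedar | 0.10 M | 0.80 equiv | 0.030 M | run made earlier |  |
| oak | 0.10 M | 1.2 equiv | 0.030 M | run made earlier |  |
| south | 0.10 M | 0.800 equiv (fed, over 5.0 min) | 0.0300 M | all else is in the flask from the start; the feed brings no volume worth counting | 25 min |
| west | 0.10 M | 0.800 equiv | 0.0300 M | everything together at the start | 25 min |
| south-west | 0.10 M (fed, over 5.0 min) | 0.800 equiv | 0.0300 M | all else is in the flask from the start; the feed brings no volume worth counting | 25 min |
| south-east | 0.10 M | 0.800 equiv (in portions, 4, over 5.0 min) | 0.0300 M | first portion at the start, last at 5.0 min | 25 min |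

- cedar (time / min: trapped intermediate / %, target / %): 6.00: 6.9, 7.8; 12.0: 13.9, 6.8; 20.0: 18.2, 6.3; 25.0: 22.4, 5.7
- oak (time / min: trapped intermediate / %, target / %): 0.667: 0.2, 27.9; 2.00: 1.0, 40.4; 3.00: 0.8, 29.6; 5.00: 3.3, 17.1

(standard deviation of a reading: 1 percentage point)

- which flask leads in amount of trapped intermediate, in percent of the substrate charged ("all alike" within 1.5 percentage points) (south / west / south-west / south-east / all alike)
- how much trapped intermediate is there at the end, in percent of the substrate charged: south
- how much trapped intermediate is there at the end, in percent of the substrate charged: west
- how much trapped intermediate is there at the end, in percent of the substrate charged: south-west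
- how much trapped intermediate is there at the end, in percent of the substrate charged: south-east

- what may be going on: target <-> isomer of the product; second intermediate -> side product; open intermediate + second intermediate -> target; partner -> second intermediate; substrate -> open intermediate; open intermediate + capture agent -> trapped intermediate

The substrate gives open intermediate and the partner gives second intermediate. These two couple to target, and open intermediate that stays uncoupled can meet capture agent. Amounts below are fractions of the substrate charge.

The bench rule treats the partner as the limiting reagent, so the uncoupled share is the charge minus the partner. For cedar, which has the recipe of west: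

uncoupled share = 20.0%

reading / uncoupled share = 22.4% / 20.0% = 1.12

The rule stops working where this ratio passes 1. Cedar already stands there at 25.0 min, with a reading of 22.4% trapped and a scatter of 1 percentage point, more than the rule allows, so the reading points to less partner coupled than was charged. The capture agent still sets a ceiling:

ceiling = 30.0%

Freezing open intermediate makes the loss of capture agent pseudo-first-order. My reckoning therefore uses the spending constant λ, the share of the remaining capture agent taken per minute. Read from cedar at 12.0 min, with the scatter of that reading:

λ = 0.0519 min⁻¹

trapped = ceiling × (1 − exp(−λt))

west at 25 min = 21.8%

In this reckoning λ goes with the open intermediate left uncoupled. My reckoning puts south-west above west but under the ceiling, and south and south-east below west.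

The forecast names south-west as the leader, with 24.5%, against 21.5% for west, 20% for south-east and 19.5% for south. Its ground for the leader: “Feeding the substrate exposes the second intermediate with little open intermediate to meet it, so much is wasted.”

The flasks give 26.3% for south-west, 21.6% for west, 18.4% for south-east and 17.8% for south, so south-west leads.

    target ⇌ isomer of the product (K = 6.80, k = 0.00870 s⁻¹)
    second intermediate → side product (k = 0.00910 s⁻¹)
    open intermediate + second intermediate → target (k = 2.20 M⁻¹ s⁻¹)
    partner → second intermediate (k = 0.0790 s⁻¹)
    substrate → open intermediate (k = 0.0120 s⁻¹)
    open intermediate + capture agent → trapped intermediate (k = 0.0320 M⁻¹ s⁻¹)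

South-west leads west by 4.7 points, the forecast had 3 points, and the margin is 1.5 points, so the order stands on either pair. West lands at 21.6% against the reckoned 21.8%. The neighbouring flask is south with 0.0075 M of capture agent, which makes its ceiling 7.50%. Its open intermediate ends at 22.2%, level with the 21.8% in west, so λ from cedar is carried over and gives 5.45%. That flask holds 5.43% of trapped intermediate at 25 min.

(All runs come from a simulation with constants of no real substance; noise was put on by code.)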